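**Strategy.** The ten-membered carbocycle is closed at the C9–C10 single bond, the C(sp3)–C(sp2) link of the homoallylic unit O–C8–C9–C10=C1 (germacrane numbering: lactone on C6/C7, ester on C8, C14 on C10). A nickel-catalysed reductive cross-electrophile coupling joins the primary C9 bromide of a C8 bromohydrin to a C10 vinyl iodide. The iodide geometry (iodine cis to C2, set by hydroxyl-directed trans-hydroalumination) becomes the ring-cis C1=C10 alkene, and the same operation leaves the C8 hydroxyl free for angeloylation. The precursor is an open-chain trans-γ-butyrolactone (C6 and C7 from an Evans aldol) carrying the Z C4=C5 alkene (locked earlier in a dihydropyranone) and both silyl-protected carbinols.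

Key step: step 14

Assumption: the copper/Tol-BINAP vinylogous aldol of step 5 is taken to attack the Si face of aldehyde 5 with the (S)-ligand; if the opposite sense is found, the ligand antipode is used and nothing else changes.

Step 1
Reactants: 1 but-2-yne-1,4-diol
Product: 2 4-[(tert-butyldimethylsilyl)oxy]but-2-yn-1-ol
Conditions: NaH (1.0 equiv), THF, 0 °C; t-BuMe2SiCl (1.0 equiv), rt
Reagents that add atoms: tert-butyldimethylsilyl chloride, CC(C)(C)[Si](C)(C)Cl
Why: The sparingly soluble monosodium alkoxide of the symmetrical diol is silylated once (monosilylation of a symmetrical diol, Williamson-type O-silylation).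

Step 2
Reactants: 2 4-[(tert-butyldimethylsilyl)oxy]but-2-yn-1-ol
Product: 4 (2Z)-4-[(tert-butyldimethylsilyl)oxy]-3-iodobut-2-en-1-ol, via alkenylalanate 3 (not isolated)
Conditions: NaAlH2(OCH2CH2OMe)2, THF, 0 °C; then I2, −78 to 0 °C
Reagents that add atoms: iodine, II
Why: Hydroxyl-directed trans-hydroalumination of the propargylic alcohol puts hydride on the proximal and aluminium on the distal alkyne carbon inside a five-membered alkoxyalanate, and iodinolysis with retention should give the Z iodide (iodine cis to CH2OH).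

Step 3
Reactants: 4 (2Z)-4-[(tert-butyldimethylsilyl)oxy]-3-iodobut-2-en-1-ol
Product: 5 (2Z)-4-[(tert-butyldimethylsilyl)oxy]-3-iodobut-2-enal
Conditions: MnO2, CH2Cl2, rt
Reagents that add atoms: none
Why: Allylic oxidation with MnO2 is neutral and should leave the Z β-iodo enal and the silyl ether untouched.

Step 4
Reactants: 6 methyl 3-methylbut-2-enoate
Product: 7 1-methoxy-3-methyl-1-(trimethylsilyloxy)buta-1,3-diene
Conditions: LiN(i-Pr)2, THF, −78 °C; Me3SiCl
Reagents that add atoms: chlorotrimethylsilane, C[Si](C)(C)Cl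
Why: γ-Deprotonation of the senecioate and O-silylation of the lithium dienolate give the vinylketene silyl acetal (used as the geometrical mixture obtained).

Step 5
Reactants: 5 (2Z)-4-[(tert-butyldimethylsilyl)oxy]-3-iodobut-2-enal; 7 1-methoxy-3-methyl-1-(trimethylsilyloxy)buta-1,3-diene
Product: 9 (6S)-6-[(1Z)-3-[(tert-butyldimethylsilyl)oxy]-2-iodoprop-1-en-1-yl]-4-methyl-5,6-dihydro-2H-pyran-2-one, via copper aldolate 8 (not isolated)
Conditions: Cu(OTf)2 (10 mol%), (S)-Tol-BINAP (11 mol%), Bu4N[Ph3SiF2] (20 mol%), THF, −78 °C to rt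
Reagents that add atoms: none
Why: In a catalytic asymmetric vinylogous Mukaiyama aldol, the chiral copper dienolate attacks through its γ-carbon on the Si face of the enal and sets C2 as S; the Z aldolate then lactonises, which fixes C4=C5 as the ring-cis alkene inside the six-membered ring.

Step 6
Reactants: 9 the dihydropyranone
Product: 10 (2Z,5S,6Z)-8-[(tert-butyldimethylsilyl)oxy]-5-hydroxy-7-iodo-N-methoxy-N,3-dimethylocta-2,6-dienamide
Conditions: MeNH(OMe)·HCl, AlMe3, CH2Cl2, 0 °C to rt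
Reagents that add atoms: N,O-dimethylhydroxylamine hydrochloride, CNOC.Cl
Why: Weinreb aminolysis with the aluminium amide opens the unsaturated δ-lactone by 1,2-attack and keeps the Z alkene.

Step 7
Reactants: 10 the hydroxy Weinreb amide
Product: 11 (2Z,5S,6Z)-5,8-bis[(tert-butyldimethylsilyl)oxy]-7-iodo-N-methoxy-N,3-dimethylocta-2,6-dienamide
Conditions: t-BuMe2SiCl, imidazole, DMF, rt
Reagents that add atoms: tert-butyldimethylsilyl chloride, CC(C)(C)[Si](C)(C)Cl
Why: Prompt silylation of the C2 hydroxyl prevents relactonisation and protects it until the last step.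

Step 8
Reactants: 11 the bis-silyl Weinreb amide
Product: 12 (2Z,5S,6Z)-5,8-bis[(tert-butyldimethylsilyl)oxy]-7-iodo-3-methylocta-2,6-dienal
Conditions: i-Bu2AlH, THF, −78 °C; Rochelle salt work-up
Reagents that add atoms: none
Why: Reduction of a Weinreb amide stops at the chelated tetrahedral intermediate and should release the Z enal without isomerisation on neutral work-up.

Step 9
Reactants: 13 (4S)-4-benzyl-1,3-oxazolidin-2-one; 14 methyl 4-chloro-4-oxobutanoate
Product: 15 methyl 4-[(4S)-4-benzyl-2-oxo-1,3-oxazolidin-3-yl]-4-oxobutanoate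
Conditions: n-BuLi, THF, −78 °C; then 14
Reagents that add atoms: none
Why: N-Acylation of the lithiated Evans auxiliary with the succinic half-ester chloride.

Step 10
Reactants: 12 the Z enal; 15 the succinoyl imide
Product: 17 (4S)-4-benzyl-3-{[(2R,3S)-2-[(1Z,4S,5Z)-4,7-bis[(tert-butyldimethylsilyl)oxy]-6-iodo-2-methylhepta-1,5-dien-1-yl]-5-oxooxolan-3-yl]carbonyl}-1,3-oxazolidin-2-one, via syn-aldol adduct 16 (not isolated)
Conditions: n-Bu2BOTf, i-Pr2NEt, CH2Cl2, −78 to 0 °C; 12, −78 to 0 °C; pH 7 buffer, MeOH, H2O2; then PPTS (cat.), CH2Cl2, rt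
Reagents that add atoms: none
Why: In the Evans syn-aldol, the Z boron enolate reacts through a Zimmerman–Traxler chair on the face opposite the benzyl group and sets C7 and C6; the new C6 hydroxyl then closes onto the methyl ester, so only the trans 6,12-lactone can form.

Step 11
Reactants: 17 the lactone imide
Product: 19 (2R,3S)-2-[(1Z,4S,5Z)-4,7-bis[(tert-butyldimethylsilyl)oxy]-6-iodo-2-methylhepta-1,5-dien-1-yl]-5-oxooxolane-3-carboxylic acid, via peroxy acid 18 (not isolated)
Conditions: LiOH, H2O2, THF–H2O, 0 °C; Na2SO3; 1 M HCl to pH 3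
Reagents that add atoms: hydrogen peroxide, OO
Why: Lithium hydroperoxide cleaves the exocyclic imide carbonyl selectively, sulfite reduces the peracid, and the trans lactone acid is the thermodynamically preferred epimer.

Step 12
Reactants: 19 the lactone acid
Product: 22 (4S,5R)-4-(bromoacetyl)-5-[(1Z,4S,5Z)-4,7-bis[(tert-butyldimethylsilyl)oxy]-6-iodo-2-methylhepta-1,5-dien-1-yl]oxolan-2-one, via acid chloride 20 (not isolated), via diazoketone 21 (not isolated)
Conditions: (COCl)2, DMF (cat.), CH2Cl2, 0 °C; Me3SiCHN2, THF–MeCN, 0 °C; HBr (33% in AcOH, 1.05 equiv), Et2O, −20 °C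
Reagents that add atoms: (trimethylsilyl)diazomethane, C[Si](C)(C)C=[N+]=[N-]; hydrogen bromide, Br
Why: Acylation of the diazoalkane (first stage of an Arndt–Eistert sequence) followed by hydrobromination with loss of N2 adds C9 as a bromomethyl ketone under non-basic conditions that spare the β-acyloxy ketone.

Step 13
Reactants: 22 the bromomethyl ketone
Product: 23 (4R,5R)-4-[(1R)-2-bromo-1-hydroxyethyl]-5-[(1Z,4S,5Z)-4,7-bis[(tert-butyldimethylsilyl)oxy]-6-iodo-2-methylhepta-1,5-dien-1-yl]oxolan-2-one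
Conditions: (R)-2-methyl-CBS-oxazaborolidine (20 mol%), BH3·SMe2, THF, −20 °C; MeOH
Reagents that add atoms: none
Why: In the Corey–Bakshi–Shibata reduction the branched C7 acts as the large and CH2Br as the small substituent, so the (R)-catalyst should give the (R)-bromohydrin, by analogy with phenacyl halides; this is the C8 configuration of the target.

Step 14
Reactants: 23 the bromohydrin vinyl iodide
Product: 24 (3aR,4S,6E,8S,10Z,11aR)-8-[(tert-butyldimethylsilyl)oxy]-6-{[(tert-butyldimethylsilyl)oxy]methyl}-4-hydroxy-10-methyl-3a,4,5,8,9,11a-hexahydrocyclodeca[b]furan-2(3H)-one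
Conditions: NiBr2·glyme (30 mol%), 4,4′-di-tert-butyl-2,2′-bipyridine (30 mol%), Mn powder (3 equiv), DMA, 40 °C, syringe-pump addition of 23 (final 2 mM)
Reagents that add atoms: none
Why: Zerovalent nickel–bipyridine adds oxidatively to the C10–I bond with retention; a low-valent nickel species abstracts bromine from C9, the primary C9 radical is captured at the alkenylnickel centre of the same molecule, and reductive elimination from trivalent nickel forms C9–C10 while Mn returns nickel to the low-valent state. The closest known reaction is the nickel-catalysed reductive coupling of alkenyl halides with primary alkyl halides, including halohydrins generated from epoxides, used here as a ring closure. The ten-membered ring closes by cross-coupling at the sp2 terminus, not by radical addition to an alkene. No stereocentre is formed: the C1=C10 geometry comes from the vinyl iodide, and C8 keeps its configuration because only C9 becomes a radical. The step needs ring closure to beat dimerisation and hydrodehalogenation, which high dilution, the trans-lactone and the two Z alkenes (folding C9 towards C10) should secure. It also needs C–I insertion to beat ionisation of the allylic lactone C6–O bond; 5-exo attack of the C9 radical on C5 is disfavoured because it would give a trans-fused bicyclo[3.3.0] system.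

Step 15
Reactants: 24 the macrocyclic hydroxy lactone
Product: 27 (3R,3aR,4S,6E,8S,10Z,11aR)-8-[(tert-butyldimethylsilyl)oxy]-6-{[(tert-butyldimethylsilyl)oxy]methyl}-3-[(dimethylamino)methyl]-4-hydroxy-10-methyl-3a,4,5,8,9,11a-hexahydrocyclodeca[b]furan-2(3H)-one, via silyl ether 25 (not isolated), via silylated Mannich base 26 (not isolated)
Conditions: Me3SiCl, Et3N, THF, 0 °C; LiN(SiMe3)2, −78 °C; CH2=NMe2+ I−, −78 to 0 °C; aq. citric acid work-up
Reagents that add atoms: N,N-dimethylmethyleneiminium iodide (Eschenmoser's salt), C=[N+](C)C.[I-]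
Why: Transient silylation of the C8 hydroxyl prevents translactonisation; the lactone lithium enolate then undergoes a Mannich reaction with the iminium salt anti to the C8 branch (this C11 centre is removed in step 16), and the trimethylsilyl group is lost on acidic work-up.

Step 16
Reactants: 27 the Mannich base
Product: 29 (3aR,4S,6E,8S,10Z,11aR)-8-[(tert-butyldimethylsilyl)oxy]-6-{[(tert-butyldimethylsilyl)oxy]methyl}-4-hydroxy-10-methyl-3-methylidene-3a,4,5,8,9,11a-hexahydrocyclodeca[b]furan-2(3H)-one, via ammonium iodide 28 (not isolated)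
Conditions: MeI, CH2Cl2–MeOH, rt; sat. aq. NaHCO3, rt
Reagents that add atoms: none
Why: Quaternisation and Hofmann-type E1cB loss of trimethylamine give the exocyclic α-methylene lactone under base too mild to move the lactone to O8.

Step 17
Reactants: 29 the α-methylene lactone alcohol; 30 angelic acid [(2Z)-2-methylbut-2-enoic acid]
Product: 32 (3aR,4S,6E,8S,10Z,11aR)-8-[(tert-butyldimethylsilyl)oxy]-6-{[(tert-butyldimethylsilyl)oxy]methyl}-10-methyl-3-methylidene-2-oxo-2,3,3a,4,5,8,9,11a-octahydrocyclodeca[b]furan-4-yl (2Z)-2-methylbut-2-enoate, via mixed anhydride 31 (not isolated)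
Conditions: 2,4,6-Cl3C6H2COCl, Et3N, toluene, rt; then 29, 75 °C
Reagents that add atoms: none
Why: Yamaguchi esterification through the trichlorobenzoyl mixed anhydride without a nucleophilic catalyst acylates the only free hydroxyl (C8) and avoids angelate-to-tiglate isomerisation.

Step 18
Reactants: 32 the bis-silyl angelate
Product: 33 (3aR,4S,6E,8S,10Z,11aR)-8-hydroxy-6-(hydroxymethyl)-10-methyl-3-methylidene-2-oxo-2,3,3a,4,5,8,9,11a-octahydrocyclodeca[b]furan-4-yl (2Z)-2-methylbut-2-enoate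
Conditions: HF·pyridine, pyridine, THF, 0 °C to rt
Reagents that add atoms: none
Why: Buffered fluoride desilylation frees the C2 and C14 hydroxyls without base, so the α-methylene lactone, the angelate and both alkenes should survive.

**Compound list**

1 | but-2-yne-1,4-diol | OCC#CCO | starting material
2 | 4-[(tert-butyldimethylsilyl)oxy]but-2-yn-1-ol | OCC#CCO[Si](C)(C)C(C)(C)C | intermediate
3 | sodium cyclic alkenyl(alkoxy)bis(2-methoxyethoxy)alanate from 2 (Al on the carbon bearing CH2OSi, ring through the alkoxide) | [Na+].COCCO[Al-]1(OCCOC)OCC=C1CO[Si](C)(C)C(C)(C)C | intermediate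
4 | (2Z)-4-[(tert-butyldimethylsilyl)oxy]-3-iodobut-2-en-1-ol | OC/C=C(\I)CO[Si](C)(C)C(C)(C)C | intermediate
5 | (2Z)-4-[(tert-butyldimethylsilyl)oxy]-3-iodobut-2-enal | O=C/C=C(\I)CO[Si](C)(C)C(C)(C)C | intermediate
6 | methyl 3-methylbut-2-enoate | COC(=O)C=C(C)C | starting material
7 | 1-methoxy-3-methyl-1-(trimethylsilyloxy)buta-1,3-diene | COC(O[Si](C)(C)C)=CC(C)=C | intermediate
8 | methyl (2Z,5S,6Z)-8-[(tert-butyldimethylsilyl)oxy]-5-hydroxy-7-iodo-3-methylocta-2,6-dienoate (present as its copper alkoxide) | COC(=O)/C=C(C)\C[C@H](O)/C=C(\I)CO[Si](C)(C)C(C)(C)C | intermediate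
9 | (6S)-6-[(1Z)-3-[(tert-butyldimethylsilyl)oxy]-2-iodoprop-1-en-1-yl]-4-methyl-5,6-dihydro-2H-pyran-2-one | O=C1C=C(C)C[C@H](O1)/C=C(\I)CO[Si](C)(C)C(C)(C)C | intermediate
10 | (2Z,5S,6Z)-8-[(tert-butyldimethylsilyl)oxy]-5-hydroxy-7-iodo-N-methoxy-N,3-dimethylocta-2,6-dienamide | CON(C)C(=O)/C=C(C)\C[C@H](O)/C=C(\I)CO[Si](C)(C)C(C)(C)C | intermediate
11 | (2Z,5S,6Z)-5,8-bis[(tert-butyldimethylsilyl)oxy]-7-iodo-N-methoxy-N,3-dimethylocta-2,6-dienamide | CON(C)C(=O)/C=C(C)\C[C@H](O[Si](C)(C)C(C)(C)C)/C=C(\I)CO[Si](C)(C)C(C)(C)C | intermediate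
12 | (2Z,5S,6Z)-5,8-bis[(tert-butyldimethylsilyl)oxy]-7-iodo-3-methylocta-2,6-dienal | O=C/C=C(C)\C[C@H](O[Si](C)(C)C(C)(C)C)/C=C(\I)CO[Si](C)(C)C(C)(C)C | intermediate
13 | (4S)-4-benzyl-1,3-oxazolidin-2-one | O=C1N[C@@H](Cc2ccccc2)CO1 | starting material
14 | methyl 4-chloro-4-oxobutanoate | COC(=O)CCC(=O)Cl | starting material
15 | methyl 4-[(4S)-4-benzyl-2-oxo-1,3-oxazolidin-3-yl]-4-oxobutanoate | COC(=O)CCC(=O)N1C(=O)OC[C@@H]1Cc1ccccc1 | intermediate
16 | methyl (3S,4R,5Z,8S,9Z)-3-{[(4S)-4-benzyl-2-oxo-1,3-oxazolidin-3-yl]carbonyl}-8,11-bis[(tert-butyldimethylsilyl)oxy]-4-hydroxy-10-iodo-6-methylundeca-5,9-dienoate | COC(=O)C[C@H](C(=O)N1C(=O)OC[C@@H]1Cc1ccccc1)[C@H](O)/C=C(C)\C[C@H](O[Si](C)(C)C(C)(C)C)/C=C(\I)CO[Si](C)(C)C(C)(C)C | intermediate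
17 | (4S)-4-benzyl-3-{[(2R,3S)-2-[(1Z,4S,5Z)-4,7-bis[(tert-butyldimethylsilyl)oxy]-6-iodo-2-methylhepta-1,5-dien-1-yl]-5-oxooxolan-3-yl]carbonyl}-1,3-oxazolidin-2-one | O=C1C[C@H](C(=O)N2C(=O)OC[C@@H]2Cc2ccccc2)[C@H](O1)/C=C(C)\C[C@H](O[Si](C)(C)C(C)(C)C)/C=C(\I)CO[Si](C)(C)C(C)(C)C | intermediate
18 | peroxy acid corresponding to acid 19 (C(=O)OOH on the lactone 3-position) | O=C1C[C@H](C(=O)OO)[C@H](O1)/C=C(C)\C[C@H](O[Si](C)(C)C(C)(C)C)/C=C(\I)CO[Si](C)(C)C(C)(C)C | intermediate
19 | (2R,3S)-2-[(1Z,4S,5Z)-4,7-bis[(tert-butyldimethylsilyl)oxy]-6-iodo-2-methylhepta-1,5-dien-1-yl]-5-oxooxolane-3-carboxylic acid | O=C1C[C@H](C(=O)O)[C@H](O1)/C=C(C)\C[C@H](O[Si](C)(C)C(C)(C)C)/C=C(\I)CO[Si](C)(C)C(C)(C)C | intermediate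
20 | acid chloride of 19 | O=C1C[C@H](C(=O)Cl)[C@H](O1)/C=C(C)\C[C@H](O[Si](C)(C)C(C)(C)C)/C=C(\I)CO[Si](C)(C)C(C)(C)C | intermediate
21 | diazomethyl ketone from 20 | O=C1C[C@H](C(=O)C=[N+]=[N-])[C@H](O1)/C=C(C)\C[C@H](O[Si](C)(C)C(C)(C)C)/C=C(\I)CO[Si](C)(C)C(C)(C)C | intermediate
22 | (4S,5R)-4-(bromoacetyl)-5-[(1Z,4S,5Z)-4,7-bis[(tert-butyldimethylsilyl)oxy]-6-iodo-2-methylhepta-1,5-dien-1-yl]oxolan-2-one | O=C1C[C@H](C(=O)CBr)[C@H](O1)/C=C(C)\C[C@H](O[Si](C)(C)C(C)(C)C)/C=C(\I)CO[Si](C)(C)C(C)(C)C | intermediate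
23 | (4R,5R)-4-[(1R)-2-bromo-1-hydroxyethyl]-5-[(1Z,4S,5Z)-4,7-bis[(tert-butyldimethylsilyl)oxy]-6-iodo-2-methylhepta-1,5-dien-1-yl]oxolan-2-one | O=C1C[C@H]([C@@H](O)CBr)[C@H](O1)/C=C(C)\C[C@H](O[Si](C)(C)C(C)(C)C)/C=C(\I)CO[Si](C)(C)C(C)(C)C | intermediate
24 | (3aR,4S,6E,8S,10Z,11aR)-8-[(tert-butyldimethylsilyl)oxy]-6-{[(tert-butyldimethylsilyl)oxy]methyl}-4-hydroxy-10-methyl-3a,4,5,8,9,11a-hexahydrocyclodeca[b]furan-2(3H)-one | C1C(=O)O[C@@H]2/C=C(/C)C[C@H](O[Si](C)(C)C(C)(C)C)/C=C(/CO[Si](C)(C)C(C)(C)C)C[C@H](O)[C@@H]12 | intermediate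
25 | 4-O-trimethylsilyl ether of 24 (silyl on the C8 oxygen, germacrane numbering) | C1C(=O)O[C@@H]2/C=C(/C)C[C@H](O[Si](C)(C)C(C)(C)C)/C=C(/CO[Si](C)(C)C(C)(C)C)C[C@H](O[Si](C)(C)C)[C@@H]12 | intermediate
26 | 4-O-trimethylsilyl ether of Mannich base 27 | CN(C)C[C@@H]1C(=O)O[C@@H]2/C=C(/C)C[C@H](O[Si](C)(C)C(C)(C)C)/C=C(/CO[Si](C)(C)C(C)(C)C)C[C@H](O[Si](C)(C)C)[C@@H]12 | intermediate
27 | (3R,3aR,4S,6E,8S,10Z,11aR)-8-[(tert-butyldimethylsilyl)oxy]-6-{[(tert-butyldimethylsilyl)oxy]methyl}-3-[(dimethylamino)methyl]-4-hydroxy-10-methyl-3a,4,5,8,9,11a-hexahydrocyclodeca[b]furan-2(3H)-one | CN(C)C[C@@H]1C(=O)O[C@@H]2/C=C(/C)C[C@H](O[Si](C)(C)C(C)(C)C)/C=C(/CO[Si](C)(C)C(C)(C)C)C[C@H](O)[C@@H]12 | intermediate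
28 | N-methyl quaternary ammonium iodide of 27 | C[N+](C)(C)C[C@@H]1C(=O)O[C@@H]2/C=C(/C)C[C@H](O[Si](C)(C)C(C)(C)C)/C=C(/CO[Si](C)(C)C(C)(C)C)C[C@H](O)[C@@H]12.[I-] | intermediate
29 | (3aR,4S,6E,8S,10Z,11aR)-8-[(tert-butyldimethylsilyl)oxy]-6-{[(tert-butyldimethylsilyl)oxy]methyl}-4-hydroxy-10-methyl-3-methylidene-3a,4,5,8,9,11a-hexahydrocyclodeca[b]furan-2(3H)-one | C=C1C(=O)O[C@@H]2/C=C(/C)C[C@H](O[Si](C)(C)C(C)(C)C)/C=C(/CO[Si](C)(C)C(C)(C)C)C[C@H](O)[C@@H]12 | intermediate
30 | angelic acid, (2Z)-2-methylbut-2-enoic acid | C/C=C(/C)C(=O)O | starting material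
31 | (2Z)-2-methylbut-2-enoic 2,4,6-trichlorobenzoic anhydride | C/C=C(/C)C(=O)OC(=O)c1c(Cl)cc(Cl)cc1Cl | intermediate
32 | (3aR,4S,6E,8S,10Z,11aR)-8-[(tert-butyldimethylsilyl)oxy]-6-{[(tert-butyldimethylsilyl)oxy]methyl}-10-methyl-3-methylidene-2-oxo-2,3,3a,4,5,8,9,11a-octahydrocyclodeca[b]furan-4-yl (2Z)-2-methylbut-2-enoate | C=C1C(=O)O[C@@H]2/C=C(/C)C[C@H](O[Si](C)(C)C(C)(C)C)/C=C(/CO[Si](C)(C)C(C)(C)C)C[C@H](OC(=O)/C(C)=C\C)[C@@H]12 | intermediate
33 | (3aR,4S,6E,8S,10Z,11aR)-8-hydroxy-6-(hydroxymethyl)-10-methyl-3-methylidene-2-oxo-2,3,3a,4,5,8,9,11a-octahydrocyclodeca[b]furan-4-yl (2Z)-2-methylbut-2-enoate (CNP0270898.1) | C=C1C(=O)O[C@@H]2/C=C(/C)C[C@H](O)/C=C(/CO)C[C@H](OC(=O)/C(C)=C\C)[C@@H]12 | target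

**Step count.** Total: 18 steps. Longest linear sequence: 16 steps (1–3, 5–8, 10–18); steps 4 and 9 prepare the two coupling partners.

**Steps most likely to fail**

Step 14 (ring closure). Dimerisation or oligomerisation, hydrodehalogenation of either halide, insertion of low-valent nickel into the allylic lactone C6–O bond, or 6-endo attack of the C9 radical on C4 may outrun ring closure. The fallback is a two-electron Negishi macrocyclisation that sets out from 23 and comes back at 24. Silylation of the C8 hydroxyl (Et3SiOTf, 2,6-lutidine) would give the triethylsilyl ether bromide F1, and Finkelstein exchange (NaI, acetone) the primary iodide F2. Zinc insertion into the C(sp3)–I bond only (Zn dust, LiCl, THF, 25 °C) would give the alkylzinc iodide F3, which with Pd(PPh3)4 at high dilution should couple with the vinyl iodide, with retention, to the silyl-protected macrocycle F4. PPTS in MeOH would then remove the triethylsilyl group and return 24.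

Step 13 (C8 carbinol). Poor facial selectivity is possible if the oxazaborolidine does not differentiate CH2Br from the C7 branch, or if the substrate bias opposes the catalyst. The fallback replaces reagent-controlled reduction by resolution of the terminal epoxide; it sets out from 22 and comes back at 23. NaBH4 (MeOH, −40 °C) would reduce 22 without control to 23 and its C8 epimer F5. K2CO3 in acetone would close both to the oxiranes, the desired epoxide F6 and the epimeric epoxide F7. Hydrolytic kinetic resolution with the (salen)Co(OAc) antipode (trivalent cobalt) that hydrolyses the 8-epi-oxirane, using 0.5 equiv H2O, would convert F7 into the diol F8 and leave F6. LiBr and AcOH in THF would reopen F6 at the primary carbon and return 23.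

Step 5 (vinylogous aldol). Insufficient enantiofacial control, formation of the non-lactonising E γ-adduct, or addition–elimination at the β-iodo enal carbon may erode the step. The fallback is an allylation, acylation and metathesis sequence that sets out from 5 and comes back at 9. Brown methallylation with (−)-B-methallyldiisopinocampheylborane (Si-face addition, Et2O, −78 °C) would give the homoallylic alcohol F9. Acryloyl chloride and Et3N would give the acrylate F10. Ring-closing metathesis with the second-generation Grubbs catalyst (CH2Cl2, 40 °C) would form the trisubstituted ring alkene and return 9.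

**Further compounds**

F1 | step 14 | triethylsilyl ether of 23 at the C8 oxygen (primary bromide) | O=C1C[C@H]([C@@H](O[Si](CC)(CC)CC)CBr)[C@H](O1)/C=C(C)\C[C@H](O[Si](C)(C)C(C)(C)C)/C=C(\I)CO[Si](C)(C)C(C)(C)C
F2 | step 14 | corresponding primary iodide | O=C1C[C@H]([C@@H](O[Si](CC)(CC)CC)CI)[C@H](O1)/C=C(C)\C[C@H](O[Si](C)(C)C(C)(C)C)/C=C(\I)CO[Si](C)(C)C(C)(C)C
F3 | step 14 | corresponding alkylzinc iodide | O=C1C[C@H]([C@@H](O[Si](CC)(CC)CC)C[Zn]I)[C@H](O1)/C=C(C)\C[C@H](O[Si](C)(C)C(C)(C)C)/C=C(\I)CO[Si](C)(C)C(C)(C)C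
F4 | step 14 | triethylsilyl ether of 24 at the C8 oxygen | C1C(=O)O[C@@H]2/C=C(/C)C[C@H](O[Si](C)(C)C(C)(C)C)/C=C(/CO[Si](C)(C)C(C)(C)C)C[C@H](O[Si](CC)(CC)CC)[C@@H]12
F5 | step 13 | C8 epimer of bromohydrin 23, (1S)-2-bromo-1-hydroxyethyl | O=C1C[C@H]([C@H](O)CBr)[C@H](O1)/C=C(C)\C[C@H](O[Si](C)(C)C(C)(C)C)/C=C(\I)CO[Si](C)(C)C(C)(C)C
F6 | step 13 | terminal epoxide from 23, (2R)-oxiran-2-yl on the lactone 4-position | O=C1C[C@H]([C@@H]2CO2)[C@H](O1)/C=C(C)\C[C@H](O[Si](C)(C)C(C)(C)C)/C=C(\I)CO[Si](C)(C)C(C)(C)C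
F7 | step 13 | epimeric terminal epoxide from F5, (2S)-oxiran-2-yl | O=C1C[C@H]([C@H]2CO2)[C@H](O1)/C=C(C)\C[C@H](O[Si](C)(C)C(C)(C)C)/C=C(\I)CO[Si](C)(C)C(C)(C)C
F8 | step 13 | 1,2-diol from hydrolysis of F7 | O=C1C[C@H]([C@H](O)CO)[C@H](O1)/C=C(C)\C[C@H](O[Si](C)(C)C(C)(C)C)/C=C(\I)CO[Si](C)(C)C(C)(C)C
F9 | step 5 | (2Z,4S)-1-[(tert-butyldimethylsilyl)oxy]-2-iodo-6-methylhepta-2,6-dien-4-ol | C=C(C)C[C@H](O)/C=C(\I)CO[Si](C)(C)C(C)(C)C
F10 | step 5 | (2Z,4S)-1-[(tert-butyldimethylsilyl)oxy]-2-iodo-6-methylhepta-2,6-dien-4-yl prop-2-enoate | C=CC(=O)O[C@@H](CC(C)=C)/C=C(\I)CO[Si](C)(C)C(C)(C)C
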